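**Retrosynthetic overview**

1. The γ-lactone (O1, C2, C3, C4, C5) is opened at the O1–C2 bond to a γ-hydroxy acid, and the benzylic CH2 on C4 is traced back to an aryl ketone.
2. The plan rests on the four-atom array made of the tertiary hydroxyl oxygen, C3, C4 and the benzylic carbon on C4. With the ketone in place this is a β-hydroxy ketone, the unmasked form of the O1–C5–C4–C3 segment of a 2-isoxazoline ring.
3. The isoxazoline is cut across O1–C5 and C3–C4 into 4-benzyloxy-3-methoxybenzonitrile oxide and an E-trisubstituted allylic alcohol. Suprafacial addition turns the E geometry into the cis arrangement of the two arylmethyl groups; a zinc tartrate bridge fixes regiochemistry and alkene face.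
4. The allylic alcohol comes from an E-selective Wittig reaction of a benzylated ester ylide with silyloxyacetaldehyde, then ester reduction; the dipole comes from O-benzylvanillin oxime.
5. Ring order: isoxazoline first (closed in the key step, opened after oxidation to the acid), lactone last. Carboxyl and silyloxymethyl are trans on the isoxazoline and can only meet after N–O cleavage.

Key step: step 7

**Remarks on the chemistry (assumptions)**

- 4-Benzyloxy-3-methoxybenzyl alcohol, O-benzylvanillin, the ester ylide and (tert-butyldimethylsilyloxy)acetaldehyde are taken as purchased.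
- The sense of induction known for allyl alcohol, where the (R,R)-tartrate gives the 5R hydroxymethyl isoxazoline, is assumed to hold for the trisubstituted allylic alcohol. The benzyl group on C5 ranks lowest there, so the 5S centre needed here is the spatially opposite one and the (S,S)-tartrate is chosen. If the sense proves reversed for this alkene, the (R,R)-ester is used instead.

**Route**

Step 1
Reactants: 1 4-benzyloxy-3-methoxybenzyl alcohol
Product: 2 4-benzyloxy-3-methoxybenzyl bromide
Conditions: PBr3 (0.4 equiv), Et2O, 0 °C to rt; used directly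
Reagents that add atoms: phosphorus tribromide (BrP(Br)Br)
Why: Bromination of a benzylic alcohol with PBr3 (SN2 displacement of the phosphite leaving group) is fast for this electron-rich substrate at 0 °C and leaves the aryl ethers alone; no stereocentre is involved and the labile bromide is used at once.

Step 2
Reactants: 2 4-benzyloxy-3-methoxybenzyl bromide; 3 ethyl (triphenylphosphoranylidene)acetate (2 equiv)
Product: 5 ethyl 3-(4-benzyloxy-3-methoxyphenyl)-2-(triphenylphosphoranylidene)propanoate, via phosphonium bromide 4 (not isolated)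
Conditions: EtOAc, reflux; precipitated phosphonium salt filtered off
Reagents that add atoms: none
Why: C-Alkylation of the ester-stabilised ylide by the reactive benzylic bromide gives salt 4, and transylidation by the second equivalent of 3 (Bestmann alkylation of a stabilised ylide) frees ylide 5 while the unsubstituted phosphonium bromide precipitates; no stereocentre is formed.

Step 3
Reactants: 5 ethyl 3-(4-benzyloxy-3-methoxyphenyl)-2-(triphenylphosphoranylidene)propanoate; 6 (tert-butyldimethylsilyloxy)acetaldehyde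
Product: 7 ethyl (E)-2-(4-benzyloxy-3-methoxybenzyl)-4-(tert-butyldimethylsilyloxy)but-2-enoate
Conditions: toluene, 90 °C
Reagents that add atoms: none
Why: Wittig olefination with an α-substituted ester-stabilised ylide is thermodynamically controlled and places the ester trans to the CH2OSi group of the aldehyde partner, so the E-enoate should strongly predominate and any Z isomer is removed by chromatography; the geometry set here later becomes the relative configuration.

Step 4
Reactants: 7 ethyl (E)-2-(4-benzyloxy-3-methoxybenzyl)-4-(tert-butyldimethylsilyloxy)but-2-enoate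
Product: 8 (E)-2-(4-benzyloxy-3-methoxybenzyl)-4-(tert-butyldimethylsilyloxy)but-2-en-1-ol
Conditions: i-Bu2AlH (2.5 equiv), CH2Cl2, −78 °C; aq. potassium sodium tartrate
Reagents that add atoms: none
Why: 1,2-Reduction of the conjugated ester by i-Bu2AlH at low temperature gives the allylic alcohol without touching the alkene geometry, the silyl ether or the benzyl ether.

Step 5
Reactants: 9 4-benzyloxy-3-methoxybenzaldehyde
Product: 10 (E)-4-benzyloxy-3-methoxybenzaldehyde oxime
Conditions: NH2OH·HCl, NaOAc, EtOH–H2O, rt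
Reagents that add atoms: hydroxylamine hydrochloride (Cl.NO)
Why: Oxime formation by condensation of the aldehyde with hydroxylamine under acetate buffer gives the E-aldoxime.

Step 6
Reactants: 10 (E)-4-benzyloxy-3-methoxybenzaldehyde oxime
Product: 11 (Z)-4-benzyloxy-N-hydroxy-3-methoxybenzimidoyl chloride
Conditions: N-chlorosuccinimide (1.0 equiv), DMF, 25–35 °C
Reagents that add atoms: N-chlorosuccinimide (O=C1CCC(=O)N1Cl)
Why: Chlorination of the aldoxime carbon with N-chlorosuccinimide in DMF (standard hydroximoyl chloride synthesis) is faster than ring chlorination for dialkoxybenzaldoximes when one equivalent is used at or below 35 °C.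

Step 7
Reactants: 8 (E)-2-(4-benzyloxy-3-methoxybenzyl)-4-(tert-butyldimethylsilyloxy)but-2-en-1-ol; 11 (Z)-4-benzyloxy-N-hydroxy-3-methoxybenzimidoyl chloride
Product: 13 [(4R,5S)-3-(4-benzyloxy-3-methoxyphenyl)-5-(4-benzyloxy-3-methoxybenzyl)-4-(tert-butyldimethylsilyloxymethyl)-4,5-dihydroisoxazol-5-yl]methanol, via nitrile oxide 12 (not isolated)
Conditions: Et2Zn (1.0 equiv), CHCl3, 0 °C; diisopropyl (S,S)-tartrate (1.0 equiv); Et2Zn (1.0 equiv); 11 (1.1 equiv) added slowly, 1,4-dioxane (additive), 0 °C; aq. NH4Cl
Reagents that add atoms: none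
Why: Diethylzinc turns 8 into its ethylzinc alkoxide and, with the tartrate and the second equivalent, dehydrochlorinates 11 to nitrile oxide 12, whose oxygen is held on the same dinuclear zinc tartrate as the allylic alkoxide; a concerted, suprafacial [3+2] cycloaddition (π4s + π2s) across the C2=C3 alkene follows. The closest known reaction type is the hydroxyl-directed nitrile oxide cycloaddition to allylic alcohols through magnesium or zinc alkoxides, in its asymmetric tartrate-mediated form. The isoxazoline ring is closed by this intermolecular 1,3-dipolar cycloaddition itself, which forms O1–C5 and C3–C4 in one event. C5 (quaternary) and C4 are set together: their relative configuration comes from the E geometry (hydroxymethyl and silyloxymethyl stay trans, arylmethyl and silyloxymethyl cis), their absolute configuration from the alkene face that the (S,S)-tartrate zinc bridge exposes. The step needs regioselectivity (dipole oxygen to the carbon bearing hydroxymethyl) and face selectivity; the first is secured by the metal bridge and reinforced by the intrinsic preference of the dipole oxygen for the more substituted alkene carbon, the second by the chiral ligand. Slow addition of 11 and the rate gain of the alkoxide should hold back dimerisation of 12 to the furoxan.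

Step 8
Reactants: 13 [(4R,5S)-3-(4-benzyloxy-3-methoxyphenyl)-5-(4-benzyloxy-3-methoxybenzyl)-4-(tert-butyldimethylsilyloxymethyl)-4,5-dihydroisoxazol-5-yl]methanol
Product: 15 (4R,5S)-3-(4-benzyloxy-3-methoxyphenyl)-5-(4-benzyloxy-3-methoxybenzyl)-4-(tert-butyldimethylsilyloxymethyl)-4,5-dihydroisoxazole-5-carboxylic acid, via aldehyde 14 (not isolated)
Conditions: TEMPO (0.2 equiv), PhI(OAc)2 (2.2 equiv), MeCN–H2O (1:1), rt
Reagents that add atoms: water (O)
Why: TEMPO/PhI(OAc)2 oxidation takes the primary alcohol through aldehyde 14 and its hydrate to the carboxylic acid in aqueous acetonitrile; C5 is quaternary, so neither epimerisation nor aromatisation to an isoxazole is possible, and silyl and benzyl ethers tolerate the near-neutral medium.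

Step 9
Reactants: 15 (4R,5S)-3-(4-benzyloxy-3-methoxyphenyl)-5-(4-benzyloxy-3-methoxybenzyl)-4-(tert-butyldimethylsilyloxymethyl)-4,5-dihydroisoxazole-5-carboxylic acid
Product: 17 (2S,3R)-2-(4-benzyloxy-3-methoxybenzyl)-3-(4-benzyloxy-3-methoxybenzoyl)-4-(tert-butyldimethylsilyloxy)-2-hydroxybutanoic acid, via hydroxy imine 16 (not isolated)
Conditions: H2 (1 atm), Raney Ni, B(OH)3, MeOH–H2O (5:1), rt; crude product taken on at once
Reagents that add atoms: water (O)
Why: Hydrogenolysis of the N–O bond over Raney Ni with B(OH)3 and hydrolysis of the resulting β-hydroxy imine in the same pot (isoxazoline unmasking to a β-hydroxy ketone) runs at room temperature and near-neutral pH, conditions under which the stereocentre α to the new ketone and the tertiary aldol are expected to hold.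

Step 10
Reactants: 17 (2S,3R)-2-(4-benzyloxy-3-methoxybenzyl)-3-(4-benzyloxy-3-methoxybenzoyl)-4-(tert-butyldimethylsilyloxy)-2-hydroxybutanoic acid
Product: 18 (2S,3S)-2-(4-benzyloxy-3-methoxybenzyl)-3-[(4-benzyloxy-3-methoxyphenyl)(hydroxy)methyl]-4-(tert-butyldimethylsilyloxy)-2-hydroxybutanoic acid (both epimers at the new carbinol carbon)
Conditions: NaBH4, MeOH, 0 °C; work-up at pH 5
Reagents that add atoms: none
Why: NaBH4 reduction of the aryl ketone (the carboxylate is inert) removes the enolisable carbonyl directly after its release, which secures the adjacent C3 stereocentre; the new carbinol centre forms as a mixture that does not matter because step 11 deletes it.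

Step 11
Reactants: 18 (2S,3S)-2-(4-benzyloxy-3-methoxybenzyl)-3-[(4-benzyloxy-3-methoxyphenyl)(hydroxy)methyl]-4-(tert-butyldimethylsilyloxy)-2-hydroxybutanoic acid
Product: 21 (3S,4R)-3-hydroxy-3,4-bis(4-hydroxy-3-methoxybenzyl)dihydrofuran-2(3H)-one (the target), via silyl ether diphenol acid 19 (not isolated), via seco acid 20 (not isolated)
Conditions: H2 (3 atm), 10% Pd/C, EtOAc–AcOH, 40 °C; filter; then 1 M aq. HCl–THF, rt
Reagents that add atoms: none
Why: Hydrogenolysis over Pd/C cleaves both aryl benzyl ethers and the benzylic C–O bond, which is activated by the para-oxygenated ring as in the hydrogenolysis of benzylic hydroxy lignans (any lactone formed onto the benzylic oxygen is a benzylic ester and is cleaved likewise), while the tertiary non-benzylic alcohol stays; dilute acid then removes the silyl ether and the γ-hydroxy acid closes the lactone (5-exo-trig acyl substitution) with both stereocentres untouched.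

**Compound list**

1 | 4-benzyloxy-3-methoxybenzyl alcohol | OCc1ccc(OCc2ccccc2)c(OC)c1 | starting material
2 | 4-benzyloxy-3-methoxybenzyl bromide | BrCc1ccc(OCc2ccccc2)c(OC)c1 | intermediate
3 | ethyl (triphenylphosphoranylidene)acetate | CCOC(=O)C=P(c1ccccc1)(c1ccccc1)c1ccccc1 | starting material
4 | [3-(4-benzyloxy-3-methoxyphenyl)-1-ethoxy-1-oxopropan-2-yl]triphenylphosphonium bromide | CCOC(=O)C(Cc1ccc(OCc2ccccc2)c(OC)c1)[P+](c1ccccc1)(c1ccccc1)c1ccccc1.[Br-] | intermediate
5 | ethyl 3-(4-benzyloxy-3-methoxyphenyl)-2-(triphenylphosphoranylidene)propanoate | CCOC(=O)C(Cc1ccc(OCc2ccccc2)c(OC)c1)=P(c1ccccc1)(c1ccccc1)c1ccccc1 | intermediate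
6 | (tert-butyldimethylsilyloxy)acetaldehyde | O=CCO[Si](C)(C)C(C)(C)C | starting material
7 | ethyl (E)-2-(4-benzyloxy-3-methoxybenzyl)-4-(tert-butyldimethylsilyloxy)but-2-enoate | CCOC(=O)/C(Cc1ccc(OCc2ccccc2)c(OC)c1)=C/CO[Si](C)(C)C(C)(C)C | intermediate
8 | (E)-2-(4-benzyloxy-3-methoxybenzyl)-4-(tert-butyldimethylsilyloxy)but-2-en-1-ol | OC/C(Cc1ccc(OCc2ccccc2)c(OC)c1)=C/CO[Si](C)(C)C(C)(C)C | intermediate
9 | 4-benzyloxy-3-methoxybenzaldehyde (O-benzylvanillin) | O=Cc1ccc(OCc2ccccc2)c(OC)c1 | starting material
10 | (E)-4-benzyloxy-3-methoxybenzaldehyde oxime | O/N=C/c1ccc(OCc2ccccc2)c(OC)c1 | intermediate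
11 | (Z)-4-benzyloxy-N-hydroxy-3-methoxybenzimidoyl chloride | O/N=C(\Cl)c1ccc(OCc2ccccc2)c(OC)c1 | intermediate
12 | 4-benzyloxy-3-methoxybenzonitrile oxide | [O-][N+]#Cc1ccc(OCc2ccccc2)c(OC)c1 | intermediate
13 | [(4R,5S)-3-(4-benzyloxy-3-methoxyphenyl)-5-(4-benzyloxy-3-methoxybenzyl)-4-(tert-butyldimethylsilyloxymethyl)-4,5-dihydroisoxazol-5-yl]methanol | OC[C@@]1(Cc2ccc(OCc3ccccc3)c(OC)c2)ON=C(c2ccc(OCc3ccccc3)c(OC)c2)[C@@H]1CO[Si](C)(C)C(C)(C)C | intermediate
14 | (4R,5S)-3-(4-benzyloxy-3-methoxyphenyl)-5-(4-benzyloxy-3-methoxybenzyl)-4-(tert-butyldimethylsilyloxymethyl)-4,5-dihydroisoxazole-5-carbaldehyde | O=C[C@@]1(Cc2ccc(OCc3ccccc3)c(OC)c2)ON=C(c2ccc(OCc3ccccc3)c(OC)c2)[C@@H]1CO[Si](C)(C)C(C)(C)C | intermediate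
15 | (4R,5S)-3-(4-benzyloxy-3-methoxyphenyl)-5-(4-benzyloxy-3-methoxybenzyl)-4-(tert-butyldimethylsilyloxymethyl)-4,5-dihydroisoxazole-5-carboxylic acid | OC(=O)[C@@]1(Cc2ccc(OCc3ccccc3)c(OC)c2)ON=C(c2ccc(OCc3ccccc3)c(OC)c2)[C@@H]1CO[Si](C)(C)C(C)(C)C | intermediate
16 | (2S,3R)-2-(4-benzyloxy-3-methoxybenzyl)-3-[(4-benzyloxy-3-methoxyphenyl)carbonimidoyl]-4-(tert-butyldimethylsilyloxy)-2-hydroxybutanoic acid | OC(=O)[C@](O)(Cc1ccc(OCc2ccccc2)c(OC)c1)[C@@H](CO[Si](C)(C)C(C)(C)C)C(=N)c1ccc(OCc2ccccc2)c(OC)c1 | intermediate
17 | (2S,3R)-2-(4-benzyloxy-3-methoxybenzyl)-3-(4-benzyloxy-3-methoxybenzoyl)-4-(tert-butyldimethylsilyloxy)-2-hydroxybutanoic acid | OC(=O)[C@](O)(Cc1ccc(OCc2ccccc2)c(OC)c1)[C@@H](CO[Si](C)(C)C(C)(C)C)C(=O)c1ccc(OCc2ccccc2)c(OC)c1 | intermediate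
18 | (2S,3S)-2-(4-benzyloxy-3-methoxybenzyl)-3-[(4-benzyloxy-3-methoxyphenyl)(hydroxy)methyl]-4-(tert-butyldimethylsilyloxy)-2-hydroxybutanoic acid, both carbinol epimers | OC(=O)[C@](O)(Cc1ccc(OCc2ccccc2)c(OC)c1)[C@@H](CO[Si](C)(C)C(C)(C)C)C(O)c1ccc(OCc2ccccc2)c(OC)c1 | intermediate
19 | (2S,3R)-4-(tert-butyldimethylsilyloxy)-2-hydroxy-2,3-bis(4-hydroxy-3-methoxybenzyl)butanoic acid | OC(=O)[C@](O)(Cc1ccc(O)c(OC)c1)[C@@H](CO[Si](C)(C)C(C)(C)C)Cc1ccc(O)c(OC)c1 | intermediate
20 | (2S,3R)-2,4-dihydroxy-2,3-bis(4-hydroxy-3-methoxybenzyl)butanoic acid | OC(=O)[C@](O)(Cc1ccc(O)c(OC)c1)[C@@H](CO)Cc1ccc(O)c(OC)c1 | intermediate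
21 | (3S,4R)-3-hydroxy-3,4-bis(4-hydroxy-3-methoxybenzyl)dihydrofuran-2(3H)-one | COc1cc(C[C@@H]2COC(=O)[C@]2(O)Cc2ccc(O)c(OC)c2)ccc1O | target

**Step count**

Total: 11 steps. Longest linear sequence: 9 steps (steps 1, 2, 3, 4, 7, 8, 9, 10, 11, from compound 1); the dipole branch (steps 5 and 6) joins at step 7.

**Steps most likely to fail, with fallbacks**

1. Step 7. The trisubstituted alkene may react slowly, so that dimerisation of the dipole competes, and the tartrate bridge may discriminate the two alkene faces less well than it does for simpler allylic alcohols.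
Fallback, setting out from 8 (with 11) and returning at 15: the cycloaddition is run on the achiral magnesium alkoxide of 8 (EtMgBr, CH2Cl2, slow addition of 11). This keeps the hydroxyl-directed regiochemistry and the geometry-derived relative configuration and should give the racemic (4R*,5S*) isoxazoline alcohol F1. Oxidation as in step 8 gives the racemic isoxazoline acid F2. Fractional crystallisation with 1-phenylethylamine (enantiomer chosen so that the wanted acid forms the less soluble salt) should give the diastereomerically pure 1-phenylethylammonium salt of the (4R,5S) acid F3. Acidification returns 15. Stereocontrol is thus moved from ligand control to classical resolution.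

2. Step 9. The freed aryl ketone may epimerise at its α-carbon, fragment by retro-aldol reaction or lose silanol by β-elimination before it is reduced, and Raney Ni may partly cleave the benzyl ethers or reduce the C=N bond.
Fallback, setting out from 15 and returning at 19: a single hydrogenation over Pd/C in AcOH–H2O (H2, 3–4 atm), in which the ketone never accumulates. The benzyl ethers go first to give the debenzylated isoxazoline acid F4. N–O hydrogenolysis and imine hydrolysis give the debenzylated keto acid F5. Its para-hydroxyaryl ketone is hydrogenolysed on the catalyst through the debenzylated benzylic alcohol F6 to 19, which is carried through the acid stage of step 11. This merges steps 9 to 11 into a reductive cascade.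

3. Step 11. Hydrogenolysis of the benzylic C–O bond may stall once the benzyl ethers are gone, or be diverted by lactonisation onto the benzylic oxygen and catalyst poisoning.
Fallback, setting out from 18 and returning at 21: ionic hydrogenation in place of catalytic hydrogenolysis. Et3SiH (excess) and CF3CO2H in CH2Cl2 at −20 to 0 °C reduce the benzylic cation, which is stabilised by the para-benzyloxy group; low temperature and excess silane are meant to outrun capture of the cation by the neighbouring arene. Aqueous CF3CO2H then removes the silyl ether and closes the lactone, giving the bis(benzyl ether) of the target F7. Neutral hydrogenolysis (H2, Pd/C, EtOAc) of the two aryl benzyl ethers gives 21.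

**Further compounds**

F1 | step 7 | racemic (4R*,5S*)-[3-(4-benzyloxy-3-methoxyphenyl)-5-(4-benzyloxy-3-methoxybenzyl)-4-(tert-butyldimethylsilyloxymethyl)-4,5-dihydroisoxazol-5-yl]methanol (one enantiomer drawn) | OC[C@@]1(Cc2ccc(OCc3ccccc3)c(OC)c2)ON=C(c2ccc(OCc3ccccc3)c(OC)c2)[C@@H]1CO[Si](C)(C)C(C)(C)C
F2 | step 7 | racemic (4R*,5S*)-3-(4-benzyloxy-3-methoxyphenyl)-5-(4-benzyloxy-3-methoxybenzyl)-4-(tert-butyldimethylsilyloxymethyl)-4,5-dihydroisoxazole-5-carboxylic acid (one enantiomer drawn) | OC(=O)[C@@]1(Cc2ccc(OCc3ccccc3)c(OC)c2)ON=C(c2ccc(OCc3ccccc3)c(OC)c2)[C@@H]1CO[Si](C)(C)C(C)(C)C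
F3 | step 7 | 1-phenylethylammonium (4R,5S)-3-(4-benzyloxy-3-methoxyphenyl)-5-(4-benzyloxy-3-methoxybenzyl)-4-(tert-butyldimethylsilyloxymethyl)-4,5-dihydroisoxazole-5-carboxylate (the structure does not show the hand of the amine) | CC([NH3+])c1ccccc1.[O-]C(=O)[C@@]1(Cc2ccc(OCc3ccccc3)c(OC)c2)ON=C(c2ccc(OCc3ccccc3)c(OC)c2)[C@@H]1CO[Si](C)(C)C(C)(C)C
F4 | step 9 | (4R,5S)-4-(tert-butyldimethylsilyloxymethyl)-3-(4-hydroxy-3-methoxyphenyl)-5-(4-hydroxy-3-methoxybenzyl)-4,5-dihydroisoxazole-5-carboxylic acid | OC(=O)[C@@]1(Cc2ccc(O)c(OC)c2)ON=C(c2ccc(O)c(OC)c2)[C@@H]1CO[Si](C)(C)C(C)(C)C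
F5 | step 9 | (2S,3R)-4-(tert-butyldimethylsilyloxy)-2-hydroxy-3-(4-hydroxy-3-methoxybenzoyl)-2-(4-hydroxy-3-methoxybenzyl)butanoic acid | OC(=O)[C@](O)(Cc1ccc(O)c(OC)c1)[C@@H](CO[Si](C)(C)C(C)(C)C)C(=O)c1ccc(O)c(OC)c1
F6 | step 9 | (2S,3S)-4-(tert-butyldimethylsilyloxy)-2-hydroxy-3-[hydroxy(4-hydroxy-3-methoxyphenyl)methyl]-2-(4-hydroxy-3-methoxybenzyl)butanoic acid, both carbinol epimers | OC(=O)[C@](O)(Cc1ccc(O)c(OC)c1)[C@@H](CO[Si](C)(C)C(C)(C)C)C(O)c1ccc(O)c(OC)c1
F7 | step 11 | (3S,4R)-3,4-bis(4-benzyloxy-3-methoxybenzyl)-3-hydroxydihydrofuran-2(3H)-one | COc1cc(C[C@@H]2COC(=O)[C@]2(O)Cc2ccc(OCc3ccccc3)c(OC)c2)ccc1OCc1ccccc1
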